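Remark on the chemistry: the target is achiral. Ring A is numbered from the carboxyl carbon (C1) and ring B from the carbon that bears the ester carbonyl (C1'). The structures involved were checked against the target and needed no correction.

## Structural features

The target is a para-depside: two benzene rings joined only by an aryl ester between the carbonyl on C1' of ring B and the C4 oxygen of ring A. Ring A is an olivetolic acid unit with a carboxylic acid on C1, a hydroxyl on C2 and an n-pentyl chain on C6. Ring B is a 2-hydroxy-4-methoxy-6-methylbenzoyl unit. There is no stereocenter, so the problem is one of regiochemistry and functional-group tolerance. The fragile points are the aryl ester (cleaved by base and nucleophiles), the salicylic-type acid of ring A (loses CO2 on heating or in strong acid) and the electron-rich rings. The real difficulty is the 1,2,4,6-pattern of ring A: four substituents must sit on defined carbons, and the chemically similar C2 and C4 oxygens must be told apart. Ring B poses the same question for its C2' and C4' oxygens. The key step uses the contiguous triad C6 (pentyl), C1 (carboxyl), C2 (oxygen) of ring A: a carbon nucleophile and a carbon electrophile on neighbouring carbons, with an oxygen beside the electrophile-bearing carbon, is the pattern left by addition across a 3-alkoxybenzyne.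

## Logic of the disconnections

**19 to 18.** The two benzyl–oxygen bonds are cut, the ester on the ring A carboxyl and the ether on C2'. They go last because the free acid decarboxylates easily and the aryl ester does not tolerate base, so the final unmasking must be neutral. The gain is that every acidic site but one is masked up to the end. The forward step must cleave benzylic C–O bonds without touching the aryl ester.

**18 to 17.** The acetal C–O bond on the C2 oxygen is cut. This oxygen must stay masked while the C4 oxygen is acylated, and the same group directs the key step. The gain is a coupling product with no free phenol. The forward step needs an acid that removes the acetal but spares both esters, which their di-ortho substitution should allow.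

**17 to 11 and 15 (through 16).** The ester bond between the C4 oxygen and the ring B carbonyl is cut, the only bond joining the rings. The route becomes convergent and each half is a simple benzoate. The forward step needs a phenol partner with C4 as its only free hydroxyl, a strongly activated acid because the carbonyl lies between two ortho substituents, and a capped C2' oxygen to prevent self-acylation.

**15 to 14, 13 and 12.** The O–benzyl bond at C2' and the O–methyl bond at C4' are cut and the methyl ester restored. Compound 12 already holds the whole carbon skeleton of ring B, so only its two hydroxyls need differentiating. The forward steps rely on the hydrogen bond from the C2' hydroxyl to the ester carbonyl, so methylation must stop at C4'. The ester hydrolysis must overcome two ortho substituents.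

**11 to 10 and 9.** The Si–O bond on the C4 oxygen and the O–benzyl bond of the ester are cut. A silyl ether on C4 and an acetal on C2 are orthogonal, so fluoride frees C4 alone. The forward steps need esterification by alkylation of the carboxylate, since the acid is too hindered for acyl substitution, and a buffered fluoride step.

**9 to 3, 5 and a one-carbon electrophile (key step).** The C6–pentyl and C1–carboxyl bonds are cut together. Adjacent carbons that carry a nucleophile-derived and an electrophile-derived group are the retron of an aryne, and the C2 oxygen next to C1 fixes the direction of addition. The gain is two C–C bonds in one operation from a 1,3,5-trisubstituted benzene with both oxygens already in place and already differentiated. The forward step demands selective removal of the proton between fluorine and the acetal, regioselective addition of 5, and that 5 outcompetes the aryllithiums for the aryne.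

**3 to 2 and 1; 5 to 4.** The acetal C–O and Si–O bonds are cut back to the symmetric diol 1, and the C–Li bond back to the chloride 4. The forward steps need monoprotection of a symmetric diol with a silyl group bulky enough to shield its neighbours and survive an alkyllithium, and installation of the acetal without isolating the chloromethyl ether.

## Other disconnections considered

**Alternative 1:** biomimetic aldol folding of ring B.
- **Cut:** the C1'–C6' bond of ring B, which unfolds that ring into a linear 3,5,7-trioxooctanoyl chain on the C4 oxygen of ring A.
- **Forward step:** benzyl 2,4-dihydroxy-6-pentylbenzoate A1 would trap, at its C4 hydroxyl, the acylketene released on heating 6-(2,4-dioxopentyl)-2,2-dimethyl-4H-1,3-dioxin-4-one A2. The triketo ester, benzyl 2-hydroxy-6-pentyl-4-[(3,5,7-trioxooctanoyl)oxy]benzoate A3, would not be isolated. An amine would promote aldol attack of chain C2 on the C7 ketone, dehydration and enolisation to benzyl 4-[(2,4-dihydroxy-6-methylbenzoyl)oxy]-2-hydroxy-6-pentylbenzoate A4.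
- **In favour:** the depside ester forms by addition of a phenol to a ketene before its carbonyl is flanked by two ortho groups, so the hindered acylation of step 10 is avoided. On this point the alternative is better than the chosen plan. Ring B needs no protecting group and the sequence mirrors the biosynthesis.
- **Against:** A4 has free hydroxyls on C2' and C4', so a late selective O-methylation is needed on a molecule with three phenols and a base-sensitive aryl ester. A3 is an activated ester whose enolised chain could lactonise to a 4-hydroxy-2-pyrone with loss of A1. A2 takes several steps. Ring A is not addressed, since A1 must still be made, most simply through the aryne step.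
- **Comparison:** structurally it builds the ring that can be bought with its substituents in place (12) and leaves the harder ring untouched. Mechanistically it replaces a question of aryne regiochemistry by one of C- versus O-cyclisation and of which phenol is methylated. In step count it is at best equal, because what is saved on 13 to 16 is spent on A2 and the methylation.

**Alternative 2:** carbonylative three-component assembly of the depside carbonyl.
- **Cut:** both bonds of the depside carbonyl, C1'–C(=O) and C(=O)–O(C4), leaving the carbonyl as a one-carbon unit.
- **Forward step:** 2-iodo-1,5-dimethoxy-3-methylbenzene A5, carbon monoxide A6 and A1 would combine under Pd(OAc)2 with a wide-bite-angle bisphosphine and an amine base. Oxidative addition of A5 to zerovalent palladium, insertion of A6 to an aroyl complex of divalent palladium and capture by the C4 phenoxide of A1 would give benzyl 4-[(2,4-dimethoxy-6-methylbenzoyl)oxy]-2-hydroxy-6-pentylbenzoate A7.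
- **In favour:** the ester is assembled catalytically from three simple pieces with no preformed hindered acid chloride, and A5 is one step from a cheap arene. In convergence it is better than the chosen plan. On ring A it is equal, since A1 would come from the same aryne chemistry.
- **Against:** A7 has a methyl ether on C2', so a chelation-directed demethylation must cleave one aryl methyl ether and spare the other and the aryl ester. Oxidative addition and insertion at an iodide flanked by methoxy and methyl are slow, and phenoxides are weak partners for acylpalladium. Pressurised A6 is a hazard the chosen plan lacks.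
- **Comparison:** structurally it relies on the same hydrogen bond on ring A that a classical acylation of A1 would use, but it trades the C2' benzyl ether (removed together with the benzyl ester in step 12) for a C2' methyl ether that needs its own cleavage step. Mechanistically it relies on catalyst behaviour at a di-ortho-substituted centre, where the chosen plan uses a stoichiometric acyl transfer. The step count after the ring A phenol is about equal, but the carbonylation and the demethylation each carry more risk than any step after the key step of the chosen plan.

**Alternative 3:** Diels–Alder construction of ring B on an aryl butynoate.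
- **Cut:** C1'–C2' and C5'–C6' of ring B, a retro-Diels–Alder that leaves the ester carbonyl, C1', C6' and the methyl group as an aryl but-2-ynoate on ring A.
- **Forward step:** benzyl 4-(but-2-ynoyloxy)-2-[(tert-butyldimethylsilyl)oxy]-6-pentylbenzoate A8 and 1,3-dimethoxy-1-(trimethylsilyloxy)buta-1,3-diene A9 would undergo [4+2] cycloaddition, the CH2 terminus of A9 bonding to the methyl-bearing alkyne carbon. Loss of methanol and desilylation on work-up would give benzyl 2-[(tert-butyldimethylsilyl)oxy]-4-[(2-hydroxy-4-methoxy-6-methylbenzoyl)oxy]-6-pentylbenzoate A10.
- **In favour:** ring B arrives with the C2' hydroxyl free and the C4' oxygen methylated, with no protecting group and no selective alkylation, and the ester is made from an unhindered alkynoic acid. On both points it is better than the chosen plan, which spends steps 7 to 9 on the oxygens of 12 and must force a hindered acylation.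
- **Against:** a β-methyl ynoate is a weak dienophile. At the temperatures it needs, A9 could degrade or attack the activated aryl ester as a carbon nucleophile, releasing the ring A phenol. The regiochemistry rests on orbital polarisation alone, and A9 is moisture-sensitive and takes two steps. A8 needs a ring A phenol with C4 free and C2 masked, the same kind of intermediate as 11, so nothing is saved on ring A.
- **Comparison:** structurally both plans need the same differentiated ring A. Mechanistically a pericyclic ring synthesis replaces a simple acyl transfer. In step count the alternative is equal or one step shorter, but its central step is less secure than steps 7 to 10.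

Key step: step 4

## Steps

Step 1
Reactants: 1 5-fluorobenzene-1,3-diol
Product: 2 3-fluoro-5-[(triisopropylsilyl)oxy]phenol
Conditions: NaH (1.0 equiv), THF, 0 °C; iPr3SiCl (1.0 equiv), 0 °C to rt
Reagents that add atoms: chlorotriisopropylsilane, CC(C)[Si](Cl)(C(C)C)C(C)C
Why: O-silylation of the monosodium phenoxide; one equivalent of base and of a bulky silyl chloride should favour the mono-ether, and the bis-ether and unreacted diol are separable and can be recycled.

Step 2
Reactants: 2 3-fluoro-5-[(triisopropylsilyl)oxy]phenol
Product: 3 1-fluoro-3-(methoxymethoxy)-5-[(triisopropylsilyl)oxy]benzene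
Conditions: CH2(OMe)2, AcCl, ZnBr2 (0.01 mol %), toluene, rt; then 2, iPr2NEt, 0 °C to rt; aq. NH4Cl quench
Reagents that add atoms: chloromethyl methyl ether, COCCl, made in the flask from dimethoxymethane, COCOC, and acetyl chloride, CC(=O)Cl
Why: Williamson-type O-alkylation of the phenol by an α-chloro ether under amine base, which the silyl ether tolerates; generating the chloro ether in solution and destroying the excess in the quench avoids handling the neat carcinogen and its bis(chloromethyl) ether contaminant.

Step 3
Reactants: 4 1-chloropentane
Product: 5 pentyllithium
Conditions: Li (2.2 equiv, ca. 1% Na), heptane, 35–40 °C, Ar; filtered and titrated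
Reagents that add atoms: lithium, [Li]
Why: Reductive lithiation of a primary alkyl chloride by lithium metal, the standard preparation of primary alkyllithiums; the hydrocarbon solvent limits Wurtz coupling and gives a solution that is stable on storage.

Step 4
Reactants: 3 1-fluoro-3-(methoxymethoxy)-5-[(triisopropylsilyl)oxy]benzene; 5 pentyllithium
Product: 9 2-(methoxymethoxy)-6-pentyl-4-[(triisopropylsilyl)oxy]benzoic acid, via ortho-lithiated fluoroarene 6 (not isolated), via 3-alkoxybenzyne 7 (not isolated), via pentylated aryllithium 8 (not isolated)
Conditions: 5 (2.5 equiv), THF, −78 °C, 1 h; −78 to −10 °C; recool to −78 °C, dry CO2; cold 1 M HCl to pH 3–4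
Reagents that add atoms: carbon dioxide, O=C=O
Why: Pentyllithium, held by the acetal oxygens of the MOM group, should remove the ring proton of 3 between fluorine and the MOM ether, the most acidic one and the only one without the bulky silyl ether as a neighbour, giving 6, which persists at −78 °C. On warming, 6 expels LiF and the aryne 7 appears in the presence of excess 5. A second equivalent of 5 adds to the aryne carbon remote from the MOM ether, because the adjacent oxygen distorts the triple bond so that this terminus is the more electrophilic and the charge then develops beside the inductively withdrawing, lithium-chelating oxygen; this gives 8, which CO2 carboxylates. The closest known reaction type is the addition of alkyllithiums to 3-alkoxybenzynes generated from 3-alkoxyfluoroarenes followed by carboxylation, the established entry to 6-alkylsalicylic acids. No ring is closed and no stereocenter is created; two carbon–carbon bonds (C6–pentyl and C1–carboxyl) are formed. Two selectivities are needed: the site of metalation, secured by the fluorine/MOM pair and the steric shield of the TIPS group, and the direction of addition, secured by the MOM oxygen next to the triple bond, against which the silyloxy group (meta to the attacked carbon) exerts only a small inductive bias the other way. An excess of 5 keeps the aryllithiums 6 and 8 from competing for 7; the hexanoic acid that the excess gives with CO2 is removed by chromatography after step 5.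

Step 5
Reactants: 9 2-(methoxymethoxy)-6-pentyl-4-[(triisopropylsilyl)oxy]benzoic acid
Product: 10 benzyl 2-(methoxymethoxy)-6-pentyl-4-[(triisopropylsilyl)oxy]benzoate
Conditions: BnBr, KHCO3, DMF, rt
Reagents that add atoms: benzyl bromide, BrCc1ccccc1
Why: SN2 alkylation of the carboxylate, which is insensitive to the two ortho substituents that would block acyl substitution at the carboxyl carbon; the weak base leaves the acetal and the aryl silyl ether intact.

Step 6
Reactants: 10 benzyl 2-(methoxymethoxy)-6-pentyl-4-[(triisopropylsilyl)oxy]benzoate
Product: 11 benzyl 4-hydroxy-2-(methoxymethoxy)-6-pentylbenzoate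
Conditions: Bu4NF, AcOH (1:1), THF, 0 °C
Reagents that add atoms: none
Why: Fluoride-induced cleavage of the aryl silyl ether, driven by the Si–F bond; acetic acid buffers the phenoxide so that the benzyl ester and the acetal stay untouched and the C4 hydroxyl alone is freed.

Step 7
Reactants: 12 methyl 2,4-dihydroxy-6-methylbenzoate (methyl orsellinate)
Product: 13 methyl 2-hydroxy-4-methoxy-6-methylbenzoate
Conditions: MeI (1.05 equiv), K2CO3 (1.1 equiv), acetone, rt to 40 °C
Reagents that add atoms: iodomethane, CI
Why: Regioselective Williamson etherification: the C4' hydroxyl is the more acidic and is free, whereas the C2' hydroxyl is tied up in a hydrogen bond to the ester carbonyl and reacts much more slowly.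

Step 8
Reactants: 13 methyl 2-hydroxy-4-methoxy-6-methylbenzoate
Product: 14 methyl 2-(benzyloxy)-4-methoxy-6-methylbenzoate
Conditions: BnBr, K2CO3, DMF, 60 °C
Reagents that add atoms: benzyl bromide, BrCc1ccccc1
Why: Williamson etherification of the chelated phenol under more forcing conditions in a dipolar aprotic solvent; the benzyl group is chosen so that it leaves together with the benzyl ester in the last step.

Step 9
Reactants: 14 methyl 2-(benzyloxy)-4-methoxy-6-methylbenzoate
Product: 15 2-(benzyloxy)-4-methoxy-6-methylbenzoic acid
Conditions: KOH, DMSO/H2O, 90 °C; then cold 1 M HCl
Reagents that add atoms: potassium hydroxide, [K+].[OH-]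
Why: Saponification of a di-ortho-substituted benzoate, which needs poorly solvated hydroxide in DMSO and heat; the ethers are inert to base and the acid is liberated cold to avoid decarboxylation.

Step 10
Reactants: 15 2-(benzyloxy)-4-methoxy-6-methylbenzoic acid; 11 benzyl 4-hydroxy-2-(methoxymethoxy)-6-pentylbenzoate
Product: 17 benzyl 4-{[2-(benzyloxy)-4-methoxy-6-methylbenzoyl]oxy}-2-(methoxymethoxy)-6-pentylbenzoate, via acid chloride 16 (not isolated)
Conditions: (COCl)2, DMF (cat.), CH2Cl2, 0 °C to rt, evaporate; then 11, Et3N, DMAP (cat.), CH2Cl2, 0 °C to rt
Reagents that add atoms: none
Why: Acid chloride formation through the Vilsmeier intermediate, then base-mediated acylation of the only free phenol; 16 has no α-hydrogen and no free hydroxyl, so neither ketene formation nor self-condensation can occur.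

Step 11
Reactants: 17 benzyl 4-{[2-(benzyloxy)-4-methoxy-6-methylbenzoyl]oxy}-2-(methoxymethoxy)-6-pentylbenzoate
Product: 18 benzyl 4-{[2-(benzyloxy)-4-methoxy-6-methylbenzoyl]oxy}-2-hydroxy-6-pentylbenzoate
Conditions: HCl (1.25 M in MeOH), THF, rt
Reagents that add atoms: none
Why: Acid-catalysed acetal exchange: the protonated MOM ether releases the phenol, helped by the hydrogen bond to the ortho ester carbonyl, and methanol captures the methoxymethyl cation; both ester carbonyls lie between two ortho substituents, so transesterification should not compete.

Step 12
Reactants: 18 benzyl 4-{[2-(benzyloxy)-4-methoxy-6-methylbenzoyl]oxy}-2-hydroxy-6-pentylbenzoate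
Product: 19 4-[(2-hydroxy-4-methoxy-6-methylbenzoyl)oxy]-2-hydroxy-6-pentylbenzoic acid
Conditions: H2 (1 atm), 10% Pd/C, EtOAc, rt
Reagents that add atoms: none
Why: Palladium-catalysed hydrogenolysis of the benzylic C–O bonds of the benzyl ester and the benzyl aryl ether under neutral conditions, which should leave the aryl ester and the decarboxylation-prone acid intact and give toluene as the only by-product.

## Compound list

1 | 5-fluorobenzene-1,3-diol | Oc1cc(O)cc(F)c1 | starting material
2 | 3-fluoro-5-[(triisopropylsilyl)oxy]phenol | CC(C)[Si](Oc1cc(O)cc(F)c1)(C(C)C)C(C)C | intermediate
3 | 1-fluoro-3-(methoxymethoxy)-5-[(triisopropylsilyl)oxy]benzene | COCOc1cc(F)cc(O[Si](C(C)C)(C(C)C)C(C)C)c1 | intermediate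
4 | 1-chloropentane | CCCCCCl | starting material
5 | pentyllithium | [Li]CCCCC | intermediate
6 | {2-fluoro-6-(methoxymethoxy)-4-[(triisopropylsilyl)oxy]phenyl}lithium | [Li]c1c(F)cc(O[Si](C(C)C)(C(C)C)C(C)C)cc1OCOC | intermediate
7 | 3-(methoxymethoxy)-5-[(triisopropylsilyl)oxy]benzyne | COCOC1=CC(O[Si](C(C)C)(C(C)C)C(C)C)=CC#C1 | intermediate
8 | {2-(methoxymethoxy)-6-pentyl-4-[(triisopropylsilyl)oxy]phenyl}lithium | [Li]c1c(CCCCC)cc(O[Si](C(C)C)(C(C)C)C(C)C)cc1OCOC | intermediate
9 | 2-(methoxymethoxy)-6-pentyl-4-[(triisopropylsilyl)oxy]benzoic acid | CCCCCc1cc(O[Si](C(C)C)(C(C)C)C(C)C)cc(OCOC)c1C(=O)O | intermediate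
10 | benzyl 2-(methoxymethoxy)-6-pentyl-4-[(triisopropylsilyl)oxy]benzoate | CCCCCc1cc(O[Si](C(C)C)(C(C)C)C(C)C)cc(OCOC)c1C(=O)OCc1ccccc1 | intermediate
11 | benzyl 4-hydroxy-2-(methoxymethoxy)-6-pentylbenzoate | CCCCCc1cc(O)cc(OCOC)c1C(=O)OCc1ccccc1 | intermediate
12 | methyl 2,4-dihydroxy-6-methylbenzoate (methyl orsellinate) | COC(=O)c1c(C)cc(O)cc1O | starting material
13 | methyl 2-hydroxy-4-methoxy-6-methylbenzoate | COC(=O)c1c(C)cc(OC)cc1O | intermediate
14 | methyl 2-(benzyloxy)-4-methoxy-6-methylbenzoate | COC(=O)c1c(C)cc(OC)cc1OCc1ccccc1 | intermediate
15 | 2-(benzyloxy)-4-methoxy-6-methylbenzoic acid | Cc1cc(OC)cc(OCc2ccccc2)c1C(=O)O | intermediate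
16 | 2-(benzyloxy)-4-methoxy-6-methylbenzoyl chloride | Cc1cc(OC)cc(OCc2ccccc2)c1C(=O)Cl | intermediate
17 | benzyl 4-{[2-(benzyloxy)-4-methoxy-6-methylbenzoyl]oxy}-2-(methoxymethoxy)-6-pentylbenzoate | CCCCCc1cc(OC(=O)c2c(C)cc(OC)cc2OCc2ccccc2)cc(OCOC)c1C(=O)OCc1ccccc1 | intermediate
18 | benzyl 4-{[2-(benzyloxy)-4-methoxy-6-methylbenzoyl]oxy}-2-hydroxy-6-pentylbenzoate | CCCCCc1cc(OC(=O)c2c(C)cc(OC)cc2OCc2ccccc2)cc(O)c1C(=O)OCc1ccccc1 | intermediate
19 | 4-[(2-hydroxy-4-methoxy-6-methylbenzoyl)oxy]-2-hydroxy-6-pentylbenzoic acid | CCCCCc1cc(OC(=O)c2c(C)cc(OC)cc2O)cc(O)c1C(=O)O | target

## Step count and risk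

Total step count: 12 (steps 1 to 12, including the preparation of 5 and the three steps to 15).
Longest linear sequence: 8 steps from 1 (steps 1, 2, 4, 5, 6, 10, 11, 12).

Steps least certain to work:

**Step 4 (key step).** The aryllithiums 6 and 8 could add to the aryne in competition with 5, leading to biaryl coupling. The addition of 5 could also be incompletely regioselective, or metalation could stray to a position next to the silyl ether, followed by silyl migration to carbon. The fallback avoids the aryne. Setting out from 3, metalation with 5 (1.1 equiv) in THF at −78 °C and quenching with CO2 at that temperature, before any LiF is lost, would give 2-fluoro-6-(methoxymethoxy)-4-[(triisopropylsilyl)oxy]benzoic acid F1. Treating F1 with 5 (2.2 equiv, THF, −78 to 0 °C) should then replace the ortho fluorine by pentyl through carboxylate-directed nucleophilic aromatic substitution, a known reaction of ortho-fluorobenzoic acids with organolithiums. Fluoride is the better leaving group than the acetal oxygen, and both ring oxygens are meta to the attacked carbon. This comes back to the route at 9.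

**Step 10.** Acyl transfer to the phenol could be slow because the carbonyl of 16 lies between two ortho substituents, so that hydrolysis of the chloride on work-up or chloride-induced loss of the ortho benzyl group gains ground. The fallback changes both the activation and the source of regiocontrol. Setting out from 11, methanolic HCl would remove the acetal to give benzyl 2,4-dihydroxy-6-pentylbenzoate F2. F2 and 15 would then be condensed with trifluoroacetic anhydride in toluene at rt. The mixed anhydride ionises towards an acylium ion, which two ortho substituents favour, and the C2 hydroxyl of F2 is held back by its hydrogen bond to the ester, so the C4 hydroxyl should be acylated. This comes back to the route at 18 and bypasses 17 and step 11.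

**Step 11.** Acid-catalysed transesterification of the aryl ester by methanol could compete with acetal cleavage, or the cleavage could stall. The fallback reverses the order of the last two operations. Setting out from 17, hydrogenolysis (H2, Pd/C, EtOAc) would give 4-[(2-hydroxy-4-methoxy-6-methylbenzoyl)oxy]-2-(methoxymethoxy)-6-pentylbenzoic acid F3. Its acetal sits next to a free carboxylic acid and should fall off in CF3CO2H/CH2Cl2 at 0 °C, with aqueous work-up and no nucleophilic solvent present. This comes back to the route at 19.

**Step 1.** Proton exchange between the product and unreacted phenoxide could level the selectivity, so that silylation at both oxygens, or at neither, lowers the throughput. The fallback turns a selective protection into a selective deprotection. Setting out from 1, exhaustive silylation (iPr3SiCl 2.2 equiv, imidazole, DMF) would give 1-fluoro-3,5-bis[(triisopropylsilyl)oxy]benzene F4. One equivalent of Bu4NF in THF at −78 °C should remove a single silyl group, since the phenoxide formed by the first cleavage makes the remaining aryloxy group a poorer leaving group. This comes back to the route at 2.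

## Further compounds

F1 | step 4 | 2-fluoro-6-(methoxymethoxy)-4-[(triisopropylsilyl)oxy]benzoic acid | OC(=O)c1c(F)cc(O[Si](C(C)C)(C(C)C)C(C)C)cc1OCOC
F2 | step 10 | benzyl 2,4-dihydroxy-6-pentylbenzoate | CCCCCc1cc(O)cc(O)c1C(=O)OCc1ccccc1
F3 | step 11 | 4-[(2-hydroxy-4-methoxy-6-methylbenzoyl)oxy]-2-(methoxymethoxy)-6-pentylbenzoic acid | CCCCCc1cc(OC(=O)c2c(C)cc(OC)cc2O)cc(OCOC)c1C(=O)O
F4 | step 1 | 1-fluoro-3,5-bis[(triisopropylsilyl)oxy]benzene | CC(C)[Si](Oc1cc(F)cc(O[Si](C(C)C)(C(C)C)C(C)C)c1)(C(C)C)C(C)C
A1 | alternative 1 | benzyl 2,4-dihydroxy-6-pentylbenzoate | CCCCCc1cc(O)cc(O)c1C(=O)OCc1ccccc1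
A2 | alternative 1 | 6-(2,4-dioxopentyl)-2,2-dimethyl-4H-1,3-dioxin-4-one | CC(=O)CC(=O)CC1=CC(=O)OC(C)(C)O1
A3 | alternative 1 | benzyl 2-hydroxy-6-pentyl-4-[(3,5,7-trioxooctanoyl)oxy]benzoate | CCCCCc1cc(OC(=O)CC(=O)CC(=O)CC(C)=O)cc(O)c1C(=O)OCc1ccccc1
A4 | alternative 1 | benzyl 4-[(2,4-dihydroxy-6-methylbenzoyl)oxy]-2-hydroxy-6-pentylbenzoate | CCCCCc1cc(OC(=O)c2c(C)cc(O)cc2O)cc(O)c1C(=O)OCc1ccccc1
A5 | alternative 2 | 2-iodo-1,5-dimethoxy-3-methylbenzene | COc1cc(C)c(I)c(OC)c1
A6 | alternative 2 | carbon monoxide | [C-]#[O+]
A7 | alternative 2 | benzyl 4-[(2,4-dimethoxy-6-methylbenzoyl)oxy]-2-hydroxy-6-pentylbenzoate | CCCCCc1cc(OC(=O)c2c(C)cc(OC)cc2OC)cc(O)c1C(=O)OCc1ccccc1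
A8 | alternative 3 | benzyl 4-(but-2-ynoyloxy)-2-[(tert-butyldimethylsilyl)oxy]-6-pentylbenzoate | CCCCCc1cc(OC(=O)C#CC)cc(O[Si](C)(C)C(C)(C)C)c1C(=O)OCc1ccccc1
A9 | alternative 3 | 1,3-dimethoxy-1-(trimethylsilyloxy)buta-1,3-diene | C=C(OC)C=C(OC)O[Si](C)(C)C
A10 | alternative 3 | benzyl 2-[(tert-butyldimethylsilyl)oxy]-4-[(2-hydroxy-4-methoxy-6-methylbenzoyl)oxy]-6-pentylbenzoate | CCCCCc1cc(OC(=O)c2c(C)cc(OC)cc2O)cc(O[Si](C)(C)C(C)(C)C)c1C(=O)OCc1ccccc1
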